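**Strategy.** Both C-prenyl bonds of the target are traced back to allyl aryl ethers on a MOM-protected quercetin, itself built from a phloroacetophenone and a protocatechualdehyde by chalcone formation and oxidative pyranone closure. The key step exploits that C8 of ring A is para to O5, which sits beside the C4 carbonyl, and that C5' of ring B is ortho to O4' while the other ortho carbon, C3', is blocked by oxygen. In one operation a prenyl group travels from O5 to C8 (Claisen then Cope) and a 1,1-dimethylallyl group from O4' to C5' (ortho-Claisen). The precursor is 3,7,3'-tri-O-MOM quercetin bearing a prenyl ether on O5 and a 1,1-dimethylallyl ether on O4'.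

Key step: step 9

Remark on the chemistry: commercial 1 (a monohydrate) is dried before use. In step 9 ring A is assumed to rearrange first (catalysed, 85 °C) and ring B second (thermal, 120 °C); the opposite order would converge on the same product.

Step 1
Reactants: 1 2,4,6-trihydroxyacetophenone
Product: 2 2,6-dihydroxy-4-(methoxymethoxy)acetophenone
Conditions: MOMCl (1.0 equiv), iPr2NEt, CH2Cl2–THF, 0 °C
Reagents that add atoms: chloromethyl methyl ether (MOMCl), COCCl
Why: O-alkylation with an α-chloro ether (Williamson type): the 4-OH, para to the acetyl group and not held in a hydrogen bond, is the most acidic phenol, so one equivalent of MOMCl in the cold should go mainly there, with the 2,4-bis-ether and unchanged 1 removed by chromatography.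

Step 2
Reactants: 2 2,6-dihydroxy-4-(methoxymethoxy)acetophenone; 3 prenyl bromide
Product: 4 2-hydroxy-4-(methoxymethoxy)-6-(prenyloxy)acetophenone
Conditions: K2CO3, acetone, 50 °C
Reagents that add atoms: none
Why: Williamson O-allylation: only one ortho-hydroxyl can chelate the ketone at a time, so the other is alkylated by the primary allylic bromide (K2CO3 in acetone favours O- over C-alkylation), and the hydroxyl left behind is locked in the chelate and should resist a second alkylation.

Step 3
Reactants: 5 3,4-dihydroxybenzaldehyde; 6 2-methylbut-3-yn-2-ol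
Product: 8 3-hydroxy-4-(2-methylbut-3-yn-2-yloxy)benzaldehyde, via 2-methylbut-3-yn-2-yl trifluoroacetate 7 (not isolated)
Conditions: (CF3CO)2O, DBU, MeCN, −5 °C (6 to 7); then 5, DBU (1.0 equiv), CuCl2·2H2O (cat.), MeCN, 0 °C, under N2
Reagents that add atoms: none
Why: Copper-catalysed propargylic etherification of a phenol with a tertiary propargylic trifluoroacetate made in the flask: one equivalent of DBU ionises only the more acidic 4-OH (para to the formyl group), and that phenoxide captures the copper-bound propargylic electrophile at the tertiary carbon under cold, mild conditions that spare the aldehyde.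

Step 4
Reactants: 8 3-hydroxy-4-(2-methylbut-3-yn-2-yloxy)benzaldehyde
Product: 9 3-(methoxymethoxy)-4-(2-methylbut-3-yn-2-yloxy)benzaldehyde
Conditions: MOMCl, iPr2NEt, CH2Cl2, 0 °C to rt
Reagents that add atoms: chloromethyl methyl ether (MOMCl), COCCl
Why: Standard MOM protection of the remaining phenol, so that ring B carries no free hydroxyl in the aldol and oxidation steps and C3' stays blocked by oxygen in the key step.

Step 5
Reactants: 4 2-hydroxy-4-(methoxymethoxy)-6-(prenyloxy)acetophenone; 9 3-(methoxymethoxy)-4-(2-methylbut-3-yn-2-yloxy)benzaldehyde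
Product: 10 (E)-1-[2-hydroxy-4-(methoxymethoxy)-6-(prenyloxy)phenyl]-3-[3-(methoxymethoxy)-4-(2-methylbut-3-yn-2-yloxy)phenyl]prop-2-en-1-one
Conditions: KOH, EtOH–H2O, 0 °C to rt
Reagents that add atoms: none
Why: Claisen–Schmidt condensation: the methyl ketone enolate adds to the non-enolisable aldehyde and E1cB dehydration gives the conjugated E-enone, while the MOM ethers, both allyl-type ethers and the terminal alkyne are inert to aqueous-alcoholic KOH at room temperature.

Step 6
Reactants: 10 the 2'-hydroxychalcone of step 5
Product: 11 3-hydroxy-7-(methoxymethoxy)-2-[3-(methoxymethoxy)-4-(2-methylbut-3-yn-2-yloxy)phenyl]-5-(prenyloxy)chromen-4-one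
Conditions: 30% aq. H2O2, aq. NaOH, MeOH, 0 °C
Reagents that add atoms: hydrogen peroxide, OO
Why: Algar–Flynn–Oyamada reaction: hydroperoxide anion attacks only the electron-poor enone, the 2'-phenoxide closes ring C at the benzylic carbon (helped by the electron-rich dialkoxyphenyl ring) and further oxidation gives the 3-hydroxyflavone; the low temperature is chosen to disfavour the five-membered closure to an aurone that a 6'-alkoxy group encourages, and the prenyl alkene and the alkyne do not react with a nucleophilic oxidant.

Step 7
Reactants: 11 the flavonol of step 6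
Product: 12 3,7-bis(methoxymethoxy)-2-[3-(methoxymethoxy)-4-(2-methylbut-3-yn-2-yloxy)phenyl]-5-(prenyloxy)chromen-4-one
Conditions: MOMCl, iPr2NEt, CH2Cl2, 0 °C to rt
Reagents that add atoms: chloromethyl methyl ether (MOMCl), COCCl
Why: O-alkylation of the acidic 3-hydroxyl, the only free hydroxyl present, which leaves O5 and the C4 carbonyl as the only chelating site for the europium catalyst and gives a group that is removed with the other MOM ethers at the end.

Step 8
Reactants: 12 the tri-MOM alkyne of step 7
Product: 13 3,7-bis(methoxymethoxy)-2-[3-(methoxymethoxy)-4-(2-methylbut-3-en-2-yloxy)phenyl]-5-(prenyloxy)chromen-4-one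
Conditions: H2 (1 atm), Pd/CaCO3 poisoned with Pb(OAc)2 (Lindlar catalyst), quinoline, EtOAc, rt, stopped after one equivalent of H2
Reagents that add atoms: none
Why: Lindlar semihydrogenation of the terminal alkyne to a vinyl group; the poisoned catalyst should leave the trisubstituted prenyl alkene and the chromone double bond alone, and placing the step directly before the rearrangement means the acid- and heat-sensitive tertiary allyl ether is not carried through other steps.

Step 9
Reactants: 13 3,7,3'-tri-O-MOM-5-O-prenyl-4'-O-(1,1-dimethylallyl)quercetin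
Product: 16 5-hydroxy-2-[4-hydroxy-3-(methoxymethoxy)-5-prenylphenyl]-3,7-bis(methoxymethoxy)-8-prenylchromen-4-one, via ring A C6 dienone 14 (not isolated), via 8-prenyl 4'-O-(1,1-dimethylallyl) ether 15 (not isolated)
Conditions: Eu(fod)3 [Eu(C10H10F7O2)3, tris(6,6,7,7,8,8,8-heptafluoro-2,2-dimethyloctane-3,5-dionato)europium] (10–20 mol%), solid NaHCO3, PhCl, 85 °C until 13 is consumed, then 120 °C until 15 is consumed
Reagents that add atoms: none
Why: Proposed new method: on ring A the europium centre binds the C4 carbonyl and O5 and so eases a chair [3,3] shift of the prenyl group from O5 to C6 (dienone 14, carrying a 1,1-dimethylallyl group), a second [3,3] (Cope) shift across C6–C7–C8 delivers it to C8 in linear form and enolisation gives the chelated 5-OH of 15; on ring B the tertiary ether on O4' then undergoes one thermal [3,3] shift to C5' and tautomerises to the 4'-phenol with a linear prenyl group. The closest known reaction types are the Eu(fod)3-catalysed para-Claisen–Cope rearrangement of 5-O-prenyl flavonoids to 8-prenyl flavonoids and the thermal ortho-Claisen rearrangement of aryl 1,1-dimethylallyl ethers; new is running both on one substrate in one flask, which should be possible because the ring B ether rearranges just above the temperature of the catalysed ring A relay and the MOM ethers on O3, O7 and O3' are spectators. No ring is closed and no stereocentre remains, the C6 centre of 14 being transient and erased by the Cope shift. The selectivity needed is positional: at C6 the Cope shift to C8 must outrun enolisation to a 6-(1,1-dimethylallyl) phenol, which the catalyst and the aprotic buffered medium favour, and on ring B only C5' carries a hydrogen, since C3' bears the MOM ether, so a shift to C3' can only revert. The solid NaHCO3 keeps the medium free of acid that would ionise the tertiary ether or close chromans.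

Step 10
Reactants: 16 3,7,3'-tri-O-MOM-8,5'-diprenylquercetin
Product: 17 Broussonol D (8,5'-diprenylquercetin)
Conditions: HCl (about 1 M) in MeOH–THF, 40 °C, quenched with NaHCO3 as soon as complete
Reagents that add atoms: none
Why: Acid-catalysed acetal exchange of the three MOM ethers with methanol; dilute acid, mild temperature and prompt quenching are chosen because the 7-OH/8-prenyl and 4'-OH/5'-prenyl pairs can cyclise to 2,2-dimethylchromans under stronger acid.

**Compound list**

1 | 2,4,6-trihydroxyacetophenone | CC(=O)c1c(O)cc(O)cc1O | starting material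
2 | 2,6-dihydroxy-4-(methoxymethoxy)acetophenone | CC(=O)c1c(O)cc(OCOC)cc1O | intermediate
3 | prenyl bromide (1-bromo-3-methylbut-2-ene) | CC(C)=CCBr | starting material
4 | 2-hydroxy-4-(methoxymethoxy)-6-(prenyloxy)acetophenone | CC(=O)c1c(O)cc(OCOC)cc1OCC=C(C)C | intermediate
5 | 3,4-dihydroxybenzaldehyde | O=Cc1ccc(O)c(O)c1 | starting material
6 | 2-methylbut-3-yn-2-ol | CC(C)(O)C#C | starting material
7 | 2-methylbut-3-yn-2-yl trifluoroacetate | CC(C)(OC(=O)C(F)(F)F)C#C | intermediate (not isolated)
8 | 3-hydroxy-4-(2-methylbut-3-yn-2-yloxy)benzaldehyde | O=Cc1ccc(OC(C)(C)C#C)c(O)c1 | intermediate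
9 | 3-(methoxymethoxy)-4-(2-methylbut-3-yn-2-yloxy)benzaldehyde | O=Cc1ccc(OC(C)(C)C#C)c(OCOC)c1 | intermediate
10 | (E)-2'-hydroxy-4'-(methoxymethoxy)-6'-(prenyloxy)-3-(methoxymethoxy)-4-(2-methylbut-3-yn-2-yloxy)chalcone | COCOc1cc(O)c(C(=O)/C=C/c2ccc(OC(C)(C)C#C)c(OCOC)c2)c(OCC=C(C)C)c1 | intermediate
11 | 5-O-prenyl-7,3'-di-O-MOM-4'-O-(2-methylbut-3-yn-2-yl)quercetin (free 3-OH) | COCOc1cc(OCC=C(C)C)c2c(=O)c(O)c(-c3ccc(OC(C)(C)C#C)c(OCOC)c3)oc2c1 | intermediate
12 | 3,7,3'-tri-O-MOM-5-O-prenyl-4'-O-(2-methylbut-3-yn-2-yl)quercetin | COCOc1cc(OCC=C(C)C)c2c(=O)c(OCOC)c(-c3ccc(OC(C)(C)C#C)c(OCOC)c3)oc2c1 | intermediate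
13 | 3,7,3'-tri-O-MOM-5-O-prenyl-4'-O-(1,1-dimethylallyl)quercetin | COCOc1cc(OCC=C(C)C)c2c(=O)c(OCOC)c(-c3ccc(OC(C)(C)C=C)c(OCOC)c3)oc2c1 | intermediate
14 | ring A dienone: 6-(2-methylbut-3-en-2-yl)-6H-chromene-4,5-dione tautomer of the ring A Claisen product (racemic at C6, transient) | COCOC1=CC2=C(C(=O)C1C(C)(C)C=C)C(=O)C(OCOC)=C(O2)c1ccc(OC(C)(C)C=C)c(OCOC)c1 | intermediate (not isolated)
15 | 5-hydroxy-8-prenyl-3,7,3'-tri-O-MOM-4'-O-(1,1-dimethylallyl)quercetin | COCOc1cc(O)c2c(=O)c(OCOC)c(-c3ccc(OC(C)(C)C=C)c(OCOC)c3)oc2c1CC=C(C)C | intermediate (not isolated)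
16 | 3,7,3'-tri-O-MOM-8,5'-diprenylquercetin | COCOc1cc(O)c2c(=O)c(OCOC)c(-c3cc(CC=C(C)C)c(O)c(OCOC)c3)oc2c1CC=C(C)C | intermediate
17 | Broussonol D | CC(C)=CCc1cc(-c2oc3c(CC=C(C)C)c(O)cc(O)c3c(=O)c2O)cc(O)c1O | target

**Totals.** Total step count: 10. Longest linear sequence: 8 steps (1 to 17 through steps 1, 2, 5–10; equally 5 to 17 through steps 3–10).

**Steps most likely to fail**

Step 9. What may go wrong: ionisation of the tertiary ether on ring B by the Lewis acid with loss of its five-carbon unit, or one of the two relays stalling while the other substrate half degrades. The two rearrangements would then be run in separate flasks, each as known chemistry. Setting out from 13, heating without any catalyst in xylene containing N,N-diethylaniline at about 130 °C should bring about only the thermal ortho-Claisen rearrangement on ring B, since the 5-O-prenyl ether needs the catalyst or a much higher temperature. This gives the phenol 3,7,3'-tri-O-MOM-5-O-prenyl-5'-C-prenylquercetin F1. After isolation, F1 is treated with Eu(fod)3 and solid NaHCO3 in PhCl at 85 °C, the established para-Claisen–Cope relay of 5-O-prenyl flavonoids, and the route is rejoined at 16.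

Step 6. What may go wrong: diversion of the ring closure towards five-membered attack and aurone formation under the influence of the 6'-alkoxy group, or incomplete oxidation. Ring C would then be closed before any oxidation, so that the aurone channel no longer exists. Setting out from 10, NaOAc in refluxing EtOH should give by intramolecular oxa-Michael addition the racemic flavanone 5-O-prenyl-7,3'-di-O-MOM-4'-O-(2-methylbut-3-yn-2-yl)eriodictyol F2. Its potassium enolate (KN(SiMe3)2, 1 equivalent, THF, −78 °C; the ketone α-hydrogen is more acidic than the alkyne hydrogen) is hydroxylated with 2-(phenylsulfonyl)-3-phenyloxaziridine (Davis-type enolate oxidation, inert to the prenyl alkene and the alkyne), anti to the C2 aryl group. This gives the racemic trans-dihydroflavonol 3-hydroxy-5-O-prenyl-7,3'-di-O-MOM-4'-O-(2-methylbut-3-yn-2-yl)eriodictyol F3. Oxidation of the α-ketol of F3 with Dess–Martin periodinane and NaHCO3 in CH2Cl2 leads, after enolisation, to the flavonol, and the route is rejoined at 11.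

Step 3. What may go wrong: binding or reduction of the copper catalyst by the free catechol, or etherification at both oxygens. The order of the two etherifications would then be reversed, so that copper only meets a monophenol. Setting out from 5, the dianion (NaH, 2 equivalents, DMF, 0 °C) should react with one equivalent of MOMCl at the more nucleophilic, less delocalised 3-oxide, the known way to 3-O-alkylated protocatechualdehydes, to give 4-hydroxy-3-(methoxymethoxy)benzaldehyde F4. F4 is then etherified with trifluoroacetate 7 (made from 6 as in step 3) under CuCl2·2H2O and DBU in MeCN at 0 °C. This gives 9 directly, where the route is rejoined, and step 4 is no longer needed.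

**Further compounds**

F1 | step 9 | 3,7,3'-tri-O-MOM-5-O-prenyl-5'-C-prenylquercetin (free 4'-OH) | COCOc1cc(OCC=C(C)C)c2c(=O)c(OCOC)c(-c3cc(CC=C(C)C)c(O)c(OCOC)c3)oc2c1
F2 | step 6 | 5-O-prenyl-7,3'-di-O-MOM-4'-O-(2-methylbut-3-yn-2-yl)eriodictyol (racemic flavanone) | COCOc1cc(OCC=C(C)C)c2c(c1)OC(c1ccc(OC(C)(C)C#C)c(OCOC)c1)CC2=O
F3 | step 6 | trans-3-hydroxy-5-O-prenyl-7,3'-di-O-MOM-4'-O-(2-methylbut-3-yn-2-yl)eriodictyol (racemic, 2R,3R enantiomer drawn) | O=C1[C@H](O)[C@@H](c3ccc(OC(C)(C)C#C)c(OCOC)c3)Oc2cc(OCOC)cc(OCC=C(C)C)c21
F4 | step 3 | 4-hydroxy-3-(methoxymethoxy)benzaldehyde | O=Cc1ccc(O)c(OCOC)c1
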